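The numbers in the tables were generated by integration with made-up constants, and the scatter is random.

I started from the ratio.

| setting | midnight | dusk | spring | flask |
|---|---|---|---|---|
| solid substrate | 0.21 M | 0.21 M | 0.10 M | 0.21 M |
| partner | 0.59 M | 0.92 M | 0.42 M | 0.420 M |
| remark | run made earlier | run made earlier | run made earlier |  |
| time |  |  |  | 8.0 min |

| run | time / min | target / % |
|---|---|---|
| midnight | 1.33 | 20.6 |
| midnight | 3.00 | 22.4 |
| midnight | 4.00 | 21.7 |
| midnight | 6.00 | 18.1 |
| midnight | 8.00 | 19.5 |
| midnight | 10.0 | 17.0 |
| dusk | 0.833 | 17.0 |
| dusk | 1.33 | 22.7 |
| dusk | 2.00 | 29.7 |
| dusk | 2.50 | 27.9 |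
| dusk | 4.00 | 24.1 |
| dusk | 6.00 | 22.0 |
| dusk | 10.0 | 22.1 |
| spring | 2.00 | 28.3 |
| spring | 4.00 | 22.5 |
| spring | 6.00 | 21.3 |
| spring | 8.00 | 22.8 |
| spring | 10.0 | 22.2 |

(scatter of a reading: 1 percentage point)

- given per volume of solution although it is solid: solid substrate
- at the start none of the solid substrate is in solution

- Tuesday's: doubling the solubility of the solid substrate, all else as stated
- Saturday's: doubling the amount of partner, all else as stated
- Monday's: doubling the dissolution coefficient of the solid substrate, all else as stated

- target at 8.0 min, in percent of the solid substrate charged
- the change that raises the amount of target at 8.0 min, in percent of the solid substrate charged most ("none" if none brings more than 2 percentage points) (Tuesday's / Saturday's / Monday's / none)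
- amount of target at 8.0 min, in percent of the solid substrate charged, after Tuesday's

1. The flask holds 2.00 equivalents of partner, that is, [partner] over [solid substrate] as charged. This number says how much partner stands ready for each unit of solid substrate.

2. I averaged the target readings from 6.00 min on. The asked time, 8.0 min, lies later than that. Midnight, with 2.81 equivalents, read 18.2 %. Dusk, with 4.38, read 22.1 %. Spring, with 4.20, read 22.1 %.

3. Was one number enough? Spring held about half the solid substrate of dusk, yet the two averages matched within the scatter of 1 percentage point. [partner] by itself failed the test: midnight held more partner than spring but read less target. So the ratio served for these runs. The ratio contains neither the solubility nor the dissolution coefficient, so I reckoned no change from Tuesday's or Monday's.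

4. Taking dusk and spring together against midnight, I read a gain of 2.6 points per equivalent. That put the flask at 16.1 %, and Tuesday's at the same value. Saturday's doubles the equivalents, which I reckoned to add 5.2 points, more than the margin of 2 points, so I chose Saturday's.

5. The forecast gave 15.5 %, a little below mine, with 15 % after Tuesday's and Saturday's as best, holding that “the yield appears to follow the partner/substrate ratio”.

6. The flask gave 16.1 %. Tuesday's gave 15.4 %, Monday's changed it by −0.45 points, and Saturday's added 4.9 points.

    solid substrate ⇌ dissolved substrate, rate k1*(cs1 - [dissolved substrate]) while solid is left; crystals form when [dissolved substrate] > cs1 (solubility = 0.130 M, k = 0.0166 /s)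
    solid substrate + target → side product B (k = 0.00833 /M/s)
    dissolved substrate + target → side product A (k = 0.166 /M/s)
    target ⇌ isomer of the product (K = 2.10, k = 0.0181 /s)
    dissolved substrate + partner → target (k = 0.0485 /M/s)

7. The neighbouring flask held 0.71 M of partner, the rest as in the flask. That is 3.38 equivalents against 2.00, so my gain per equivalent put it at 19.7 %. It gave 20.0 %. Side product A stood at 48.0 % in the flask and at 35.8 % in the neighbouring flask.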